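Ring C is disconnected at O1–C8a. Because O1 is both the oxygen borne by the C2 stereocentre and the ether oxygen on C8a of ring A, ring C can be closed by palladium-catalysed etherification of a secondary benzylic alcohol with an ortho aryl bromide, and the C2–O bond with its S configuration is never broken. This one operation completes the flavan framework. The precursor is a homoallylic alcohol made by catalytic asymmetric allylboration of the ring B aldehyde with a 2-(2-bromoaryl)allylboronate. Its 1,1-disubstituted alkene stands in for the C4 carbonyl, which is released afterwards by oxidative cleavage before the three benzyl ethers are removed.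

Key step: step 10

Remark: in step 9 the S catalyst is chosen on the assumption that aldehyde 13 shows the facial preference known for simple aryl aldehydes; if a first run shows the opposite sense, the R catalyst is used with no other change.

Step 1
Reactants: 1 5-bromobenzene-1,3-diol
Product: 3 1-(2-bromo-4,6-dihydroxyphenyl)ethan-1-one, via ketiminium chloride 2 (not isolated)
Conditions: MeCN, ZnCl2, HCl (g), Et2O, 0 °C to rt; then H2O, reflux
Reagents that add atoms: acetonitrile CC#N; water O
Why: Houben–Hoesch acylation, in which the nitrilium ion attacks C4 of the resorcinol (ortho to one hydroxyl and para to the other, as with orcinol) and hot water hydrolyses the ketiminium salt to the methyl ketone; acylating before benzylation keeps Lewis acids away from benzyl ethers.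

Step 2
Reactants: 3 1-(2-bromo-4,6-dihydroxyphenyl)ethan-1-one
Product: 4 1-[2,4-bis(benzyloxy)-6-bromophenyl]ethan-1-one
Conditions: BnBr (2.4 equiv), K2CO3, DMF, 60 °C
Reagents that add atoms: benzyl bromide BrCc1ccccc1
Why: Williamson etherification of both phenols, the hydroxyl next to the acetyl group reacting in warm DMF because the flanking bromine twists the carbonyl out of the ring plane and weakens its hydrogen bond.

Step 3
Reactants: 4 1-[2,4-bis(benzyloxy)-6-bromophenyl]ethan-1-one
Product: 6 1-[2,4-bis(benzyloxy)-6-bromophenyl]ethenyl trifluoromethanesulfonate, via potassium enolate 5 (not isolated)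
Conditions: KN(SiMe3)2 (1.05 equiv), THF, −78 °C; then PhNTf2, −78 to 0 °C
Reagents that add atoms: N-phenylbis(trifluoromethanesulfonimide) FC(F)(F)S(=O)(=O)N(c1ccccc1)S(=O)(=O)C(F)(F)F
Why: Enol triflate formation, in which the ketone has a single enolisable carbon and its potassium enolate is sulfonylated on oxygen, turning a carbonyl that is shielded by two ortho substituents into a cross-coupling handle.

Step 4
Reactants: 6 1-[2,4-bis(benzyloxy)-6-bromophenyl]ethenyl trifluoromethanesulfonate
Product: 7 2-{2-[2,4-bis(benzyloxy)-6-bromophenyl]prop-2-en-1-yl}-4,4,5,5-tetramethyl-1,3,2-dioxaborolane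
Conditions: ICH2Bpin, Zn powder, THF, rt; then 6, Pd(PPh3)4 (5 mol %), THF, rt to 40 °C
Reagents that add atoms: 2-(iodomethyl)-4,4,5,5-tetramethyl-1,3,2-dioxaborolane CC1(C)OB(CI)OC1(C)C
Why: Negishi cross-coupling of (pinacolatoboryl)methylzinc iodide with an alkenyl triflate, in which Pd(PPh3)4 inserts into the vinyl C–OTf bond near room temperature much faster than into the aryl C–Br bond and the base-free medium leaves the allylboronate untouched.

Step 5
Reactants: 8 1-(2,3-dihydroxyphenyl)ethan-1-one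
Product: 9 1-(5-bromo-2,3-dihydroxyphenyl)ethan-1-one
Conditions: Br2 (1.0 equiv), NaOAc, AcOH, 15 °C
Reagents that add atoms: bromine BrBr
Why: Electrophilic aromatic bromination at C5, which is para to the 2-hydroxyl and meta to the acetyl group and is where 2,3-dihydroxybenzoyl compounds take up electrophiles, while the acetate buffer holds back acid-catalysed bromination of the methyl ketone.

Step 6
Reactants: 9 1-(5-bromo-2,3-dihydroxyphenyl)ethan-1-one
Product: 11 6-bromo-8-hydroxy-2,2-dimethyl-2,3-dihydro-4H-chromen-4-one, via aryl prenyl ketone 10 (not isolated)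
Conditions: acetone (excess), pyrrolidine (0.5 equiv), MeOH, 50 °C, under N2
Reagents that add atoms: acetone CC(C)=O
Why: Kabbe condensation, in which amine-mediated aldol condensation with acetone gives the enone and the 2-hydroxyl, the only phenol that can reach it, closes the pyranone by oxa-Michael addition, leaving the other hydroxyl free at C8.

Step 7
Reactants: 11 6-bromo-8-hydroxy-2,2-dimethyl-2,3-dihydro-4H-chromen-4-one
Product: 12 8-(benzyloxy)-6-bromo-2,2-dimethyl-2,3-dihydro-4H-chromen-4-one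
Conditions: BnBr, K2CO3, DMF, rt to 50 °C
Reagents that add atoms: benzyl bromide BrCc1ccccc1
Why: Williamson etherification of the single remaining phenol under mild carbonate conditions that do not open the 2,2-dimethylchromanone.

Step 8
Reactants: 12 8-(benzyloxy)-6-bromo-2,2-dimethyl-2,3-dihydro-4H-chromen-4-one
Product: 13 8-(benzyloxy)-2,2-dimethyl-4-oxo-3,4-dihydro-2H-chromene-6-carbaldehyde
Conditions: CO/H2 (1:1, 5 bar), Pd(OAc)2 (1 mol %), di(1-adamantyl)-n-butylphosphine (3 mol %), TMEDA, toluene, 100 °C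
Reagents that add atoms: carbon monoxide [C-]#[O+]
Why: Palladium-catalysed reductive carbonylation of an aryl bromide (oxidative addition, CO insertion, hydrogenolysis of the acyl–palladium bond), which installs the formyl group without any organometallic reagent that would attack the ring B ketone.

Step 9
Reactants: 13 8-(benzyloxy)-2,2-dimethyl-4-oxo-3,4-dihydro-2H-chromene-6-carbaldehyde; 7 2-{2-[2,4-bis(benzyloxy)-6-bromophenyl]prop-2-en-1-yl}-4,4,5,5-tetramethyl-1,3,2-dioxaborolane
Product: 15 8-(benzyloxy)-6-{(1S)-3-[2,4-bis(benzyloxy)-6-bromophenyl]-1-hydroxybut-3-en-1-yl}-2,2-dimethyl-2,3-dihydro-4H-chromen-4-one, via pinacol borate ester 14 (not isolated)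
Conditions: (S)-TRIP [(S)-3,3′-bis(2,4,6-triisopropylphenyl)-1,1′-binaphthyl-2,2′-diyl hydrogen phosphate] (5 mol %), toluene, −30 °C; aq. NaHCO3 work-up
Reagents that add atoms: none
Why: Chiral phosphoric acid-catalysed allylboration through a closed chair transition state with the acid hydrogen-bonded to a boronate oxygen and to the formyl hydrogen, in which the S catalyst is expected to send the allyl group to the Si face of the aldehyde and so set C2 as S, while the far less electrophilic ring B ketone does not react.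

Step 10
Reactants: 15 8-(benzyloxy)-6-{(1S)-3-[2,4-bis(benzyloxy)-6-bromophenyl]-1-hydroxybut-3-en-1-yl}-2,2-dimethyl-2,3-dihydro-4H-chromen-4-one
Product: 16 8-(benzyloxy)-6-[(2S)-5,7-bis(benzyloxy)-4-methylidene-3,4-dihydro-2H-chromen-2-yl]-2,2-dimethyl-2,3-dihydro-4H-chromen-4-one
Conditions: Pd(OAc)2 (5 mol %), rac-2-(di-tert-butylphosphino)-1,1′-binaphthyl (6 mol %), Cs2CO3 (1.5 equiv), toluene, 70 °C; filtered and carried on without acidic contact
Reagents that add atoms: none
Why: Zerovalent palladium, formed in the flask from Pd(OAc)2 and the phosphine, inserts into the C8a–Br bond, carbonate-assisted exchange of bromide for the tethered C2 alkoxide gives a seven-membered aryl(alkoxo)palladium chelate, and C–O reductive elimination forms O1–C8a and returns the catalyst. The closest known reaction is the intramolecular Buchwald–Hartwig etherification of secondary alcohols with aryl bromides that gives chromans. Ring C, the only ring closed, forms as a six-membered ring by bonding of the alkoxide oxygen to the metal-bound aryl carbon, formally a 6-exo closure reached by contraction of the seven-membered palladacycle. No stereocentre is created and the C2–O bond is not broken, so the S configuration from step 9 is carried through unchanged. Reductive elimination has to outrun β-hydride elimination and β-allyl fragmentation of the secondary benzylic alkoxide, which the bulky electron-rich di-tert-butylbiarylphosphine and the favourable ring size should secure, and insertion is not retarded because the bromide has one ortho substituent and no ortho or para oxygen. Keeping C4 as a methylidene group leaves no β-hydroxy ketone to dehydrate or cleave by retro-aldol reaction under the carbonate base, which is also weak enough to spare the ring B chromanone.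

Step 11
Reactants: 16 8-(benzyloxy)-6-[(2S)-5,7-bis(benzyloxy)-4-methylidene-3,4-dihydro-2H-chromen-2-yl]-2,2-dimethyl-2,3-dihydro-4H-chromen-4-one
Product: 18 (2S)-5,7-bis(benzyloxy)-2-[8-(benzyloxy)-2,2-dimethyl-4-oxo-3,4-dihydro-2H-chromen-6-yl]-2,3-dihydro-4H-chromen-4-one, via C4 diol 17 (not isolated)
Conditions: OsO4 (2 mol %), NaIO4 (4 equiv), 2,6-lutidine, dioxane/H2O (3:1), rt
Reagents that add atoms: osmium tetroxide O=[Os](=O)(=O)=O; sodium periodate [Na+].[O-]I(=O)(=O)=O
Why: Lemieux–Johnson oxidation, in which osmium-catalysed dihydroxylation of the only alkene and periodate cleavage of the diol release the C4 ketone, and the 2,6-lutidine buffer keeps the medium near neutral so that the new flavanone does not open to a chalcone and C2 keeps its configuration.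

Step 12
Reactants: 18 (2S)-5,7-bis(benzyloxy)-2-[8-(benzyloxy)-2,2-dimethyl-4-oxo-3,4-dihydro-2H-chromen-6-yl]-2,3-dihydro-4H-chromen-4-one
Product: 19 (2S)-5,7-dihydroxy-2-(8-hydroxy-2,2-dimethyl-4-oxo-3,4-dihydro-2H-chromen-6-yl)-2,3-dihydro-4H-chromen-4-one
Conditions: H2 (1 atm), Pd/C (10 wt %), EtOAc/MeOH (1:1), rt, stopped after uptake of three equivalents
Reagents that add atoms: none
Why: Catalytic hydrogenolysis of the three benzyl ethers under neutral conditions, which should free the phenols faster than the benzylic C2–O1 bond or the aryl ketones are reduced and cannot epimerise C2 through ring opening as a basic deprotection could.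

Compound list
1 | 5-bromobenzene-1,3-diol | Oc1cc(O)cc(Br)c1 | starting material
2 | 1-(2-bromo-4,6-dihydroxyphenyl)ethan-1-iminium chloride | CC(=[NH2+])c1c(O)cc(O)cc1Br.[Cl-] | intermediate (not isolated)
3 | 1-(2-bromo-4,6-dihydroxyphenyl)ethan-1-one | CC(=O)c1c(O)cc(O)cc1Br | intermediate
4 | 1-[2,4-bis(benzyloxy)-6-bromophenyl]ethan-1-one | CC(=O)c1c(OCc2ccccc2)cc(OCc2ccccc2)cc1Br | intermediate
5 | potassium 1-[2,4-bis(benzyloxy)-6-bromophenyl]ethen-1-olate | [K+].[O-]C(=C)c1c(OCc2ccccc2)cc(OCc2ccccc2)cc1Br | intermediate (not isolated)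
6 | 1-[2,4-bis(benzyloxy)-6-bromophenyl]ethenyl trifluoromethanesulfonate | C=C(OS(=O)(=O)C(F)(F)F)c1c(OCc2ccccc2)cc(OCc2ccccc2)cc1Br | intermediate
7 | 2-{2-[2,4-bis(benzyloxy)-6-bromophenyl]prop-2-en-1-yl}-4,4,5,5-tetramethyl-1,3,2-dioxaborolane | C=C(CB1OC(C)(C)C(C)(C)O1)c1c(OCc2ccccc2)cc(OCc2ccccc2)cc1Br | intermediate
8 | 1-(2,3-dihydroxyphenyl)ethan-1-one | CC(=O)c1cccc(O)c1O | starting material
9 | 1-(5-bromo-2,3-dihydroxyphenyl)ethan-1-one | CC(=O)c1cc(Br)cc(O)c1O | intermediate
10 | 1-(5-bromo-2,3-dihydroxyphenyl)-3-methylbut-2-en-1-one | CC(C)=CC(=O)c1cc(Br)cc(O)c1O | intermediate (not isolated)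
11 | 6-bromo-8-hydroxy-2,2-dimethyl-2,3-dihydro-4H-chromen-4-one | CC1(C)CC(=O)c2cc(Br)cc(O)c2O1 | intermediate
12 | 8-(benzyloxy)-6-bromo-2,2-dimethyl-2,3-dihydro-4H-chromen-4-one | CC1(C)CC(=O)c2cc(Br)cc(OCc3ccccc3)c2O1 | intermediate
13 | 8-(benzyloxy)-2,2-dimethyl-4-oxo-3,4-dihydro-2H-chromene-6-carbaldehyde | CC1(C)CC(=O)c2cc(C=O)cc(OCc3ccccc3)c2O1 | intermediate
14 | 8-(benzyloxy)-6-{(1S)-3-[2,4-bis(benzyloxy)-6-bromophenyl]-1-[(4,4,5,5-tetramethyl-1,3,2-dioxaborolan-2-yl)oxy]but-3-en-1-yl}-2,2-dimethyl-2,3-dihydro-4H-chromen-4-one | CC1(C)CC(=O)c2cc([C@@H](OB3OC(C)(C)C(C)(C)O3)CC(=C)c3c(Br)cc(OCc4ccccc4)cc3OCc3ccccc3)cc(OCc3ccccc3)c2O1 | intermediate (not isolated)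
15 | 8-(benzyloxy)-6-{(1S)-3-[2,4-bis(benzyloxy)-6-bromophenyl]-1-hydroxybut-3-en-1-yl}-2,2-dimethyl-2,3-dihydro-4H-chromen-4-one | CC1(C)CC(=O)c2cc([C@@H](O)CC(=C)c3c(Br)cc(OCc4ccccc4)cc3OCc3ccccc3)cc(OCc3ccccc3)c2O1 | intermediate
16 | 8-(benzyloxy)-6-[(2S)-5,7-bis(benzyloxy)-4-methylidene-3,4-dihydro-2H-chromen-2-yl]-2,2-dimethyl-2,3-dihydro-4H-chromen-4-one | CC1(C)CC(=O)c2cc([C@@H]3CC(=C)c4c(OCc5ccccc5)cc(OCc5ccccc5)cc4O3)cc(OCc3ccccc3)c2O1 | intermediate
17 | 8-(benzyloxy)-6-[(2S)-5,7-bis(benzyloxy)-4-hydroxy-4-(hydroxymethyl)-3,4-dihydro-2H-chromen-2-yl]-2,2-dimethyl-2,3-dihydro-4H-chromen-4-one (both C4 epimers) | CC1(C)CC(=O)c2cc([C@@H]3CC(O)(CO)c4c(OCc5ccccc5)cc(OCc5ccccc5)cc4O3)cc(OCc3ccccc3)c2O1 | intermediate (not isolated)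
18 | (2S)-5,7-bis(benzyloxy)-2-[8-(benzyloxy)-2,2-dimethyl-4-oxo-3,4-dihydro-2H-chromen-6-yl]-2,3-dihydro-4H-chromen-4-one | CC1(C)CC(=O)c2cc([C@@H]3CC(=O)c4c(OCc5ccccc5)cc(OCc5ccccc5)cc4O3)cc(OCc3ccccc3)c2O1 | intermediate
19 | (2S)-5,7-dihydroxy-2-(8-hydroxy-2,2-dimethyl-4-oxo-3,4-dihydro-2H-chromen-6-yl)-2,3-dihydro-4H-chromen-4-one | CC1(C)CC(=O)c2cc([C@@H]3CC(=O)c4c(O)cc(O)cc4O3)cc(O)c2O1 | target

Total step count: 12. Longest linear sequence: 8 steps (steps 1–4 or steps 5–8, followed by steps 9–12).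

Steps most likely to fail

Step 10. The alkoxo(aryl)palladium intermediate may undergo β-hydride elimination, which oxidises the carbinol and reduces the C–Br bond, and the palladium hydride so formed may move the exocyclic double bond into ring C. The fallback closes ring C at O1–C2 by displacement instead of at O1–C8a; it sets out from 13 and 7 and comes back at 16. The allylboration is run with (R)-TRIP and should give, through the pinacol borate of the (1R)-alcohol F1, the (1R)-enantiomer of 15 F2. Miyaura borylation (B2pin2, PdCl2(dppf), KOAc, dioxane, 80 °C) converts its bromide into the aryl pinacol boronate F3, and oxidation (NaBO3·4H2O, THF/H2O, rt) gives the phenol F4. Mitsunobu cyclisation (PPh3, DIAD, THF, 0 °C) then joins the phenol oxygen to C2 with inversion, so the R carbinol should give 16 with the S configuration.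

Step 9. Facial discrimination may be poor with the bulky 2-arylallyl reagent, or turnover may be slow enough for the uncatalysed racemic pathway to compete. The fallback replaces catalyst control by resolution; it sets out from 13 and 7 and comes back at 15. The allylboration is run without chiral catalyst (toluene, 40 °C) and gives, through the racemic pinacol borate F5, the racemic alcohol F6. Esterification with (S)-2-methoxy-2-phenylacetic acid (DCC, DMAP, CH2Cl2, 0 °C) gives the (1S)-carbinol ester F7 and the (1R)-carbinol ester F8, which are separated by chromatography or crystallisation. Methanolysis of F7 (K2CO3, MeOH, rt) returns 15.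

Step 4. Chemoselectivity may be lost if palladium inserts into the aryl C–Br bond as well, or oxidative addition at the shielded vinyl carbon may be too slow. The fallback avoids palladium and builds the allylboronate by C–B bond formation; it sets out from 4 and comes back at 7. Wittig methylenation (Ph3PCH3Br, KOt-Bu, THF, reflux) gives 1,5-bis(benzyloxy)-3-bromo-2-(prop-1-en-2-yl)benzene F9. Ionic allylic bromination (NBS, catalytic TsOH, THF, reflux) gives 1,5-bis(benzyloxy)-3-bromo-2-(3-bromoprop-1-en-2-yl)benzene F10. Copper-catalysed borylation of the allylic bromide (B2pin2, CuI, PPh3, LiOMe, DMF, rt) gives 7.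

Further compounds
F1 | step 10 | 8-(benzyloxy)-6-{(1R)-3-[2,4-bis(benzyloxy)-6-bromophenyl]-1-[(4,4,5,5-tetramethyl-1,3,2-dioxaborolan-2-yl)oxy]but-3-en-1-yl}-2,2-dimethyl-2,3-dihydro-4H-chromen-4-one (not isolated) | CC1(C)CC(=O)c2cc([C@H](OB3OC(C)(C)C(C)(C)O3)CC(=C)c3c(Br)cc(OCc4ccccc4)cc3OCc3ccccc3)cc(OCc3ccccc3)c2O1
F2 | step 10 | 8-(benzyloxy)-6-{(1R)-3-[2,4-bis(benzyloxy)-6-bromophenyl]-1-hydroxybut-3-en-1-yl}-2,2-dimethyl-2,3-dihydro-4H-chromen-4-one | CC1(C)CC(=O)c2cc([C@H](O)CC(=C)c3c(Br)cc(OCc4ccccc4)cc3OCc3ccccc3)cc(OCc3ccccc3)c2O1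
F3 | step 10 | 8-(benzyloxy)-6-{(1R)-3-[2,4-bis(benzyloxy)-6-(4,4,5,5-tetramethyl-1,3,2-dioxaborolan-2-yl)phenyl]-1-hydroxybut-3-en-1-yl}-2,2-dimethyl-2,3-dihydro-4H-chromen-4-one | CC1(C)CC(=O)c2cc([C@H](O)CC(=C)c3c(B4OC(C)(C)C(C)(C)O4)cc(OCc4ccccc4)cc3OCc3ccccc3)cc(OCc3ccccc3)c2O1
F4 | step 10 | 8-(benzyloxy)-6-{(1R)-3-[2,4-bis(benzyloxy)-6-hydroxyphenyl]-1-hydroxybut-3-en-1-yl}-2,2-dimethyl-2,3-dihydro-4H-chromen-4-one | CC1(C)CC(=O)c2cc([C@H](O)CC(=C)c3c(O)cc(OCc4ccccc4)cc3OCc3ccccc3)cc(OCc3ccccc3)c2O1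
F5 | step 9 | racemic 8-(benzyloxy)-6-{3-[2,4-bis(benzyloxy)-6-bromophenyl]-1-[(4,4,5,5-tetramethyl-1,3,2-dioxaborolan-2-yl)oxy]but-3-en-1-yl}-2,2-dimethyl-2,3-dihydro-4H-chromen-4-one (not isolated) | CC1(C)CC(=O)c2cc(C(OB3OC(C)(C)C(C)(C)O3)CC(=C)c3c(Br)cc(OCc4ccccc4)cc3OCc3ccccc3)cc(OCc3ccccc3)c2O1
F6 | step 9 | racemic 8-(benzyloxy)-6-{3-[2,4-bis(benzyloxy)-6-bromophenyl]-1-hydroxybut-3-en-1-yl}-2,2-dimethyl-2,3-dihydro-4H-chromen-4-one | CC1(C)CC(=O)c2cc(C(O)CC(=C)c3c(Br)cc(OCc4ccccc4)cc3OCc3ccccc3)cc(OCc3ccccc3)c2O1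
F7 | step 9 | (1S)-1-[8-(benzyloxy)-2,2-dimethyl-4-oxo-3,4-dihydro-2H-chromen-6-yl]-3-[2,4-bis(benzyloxy)-6-bromophenyl]but-3-en-1-yl (2S)-2-methoxy-2-phenylacetate | CC1(C)CC(=O)c2cc([C@@H](OC(=O)[C@@H](OC)c3ccccc3)CC(=C)c3c(Br)cc(OCc4ccccc4)cc3OCc3ccccc3)cc(OCc3ccccc3)c2O1
F8 | step 9 | (1R)-1-[8-(benzyloxy)-2,2-dimethyl-4-oxo-3,4-dihydro-2H-chromen-6-yl]-3-[2,4-bis(benzyloxy)-6-bromophenyl]but-3-en-1-yl (2S)-2-methoxy-2-phenylacetate | CC1(C)CC(=O)c2cc([C@H](OC(=O)[C@@H](OC)c3ccccc3)CC(=C)c3c(Br)cc(OCc4ccccc4)cc3OCc3ccccc3)cc(OCc3ccccc3)c2O1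
F9 | step 4 | 1,5-bis(benzyloxy)-3-bromo-2-(prop-1-en-2-yl)benzene | C=C(C)c1c(OCc2ccccc2)cc(OCc2ccccc2)cc1Br
F10 | step 4 | 1,5-bis(benzyloxy)-3-bromo-2-(3-bromoprop-1-en-2-yl)benzene | C=C(CBr)c1c(OCc2ccccc2)cc(OCc2ccccc2)cc1Br
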